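Catalyst charged over substrates charged is a ratio you can take before anything stirs: if each catalyst holds one substrate, 10.0 % of the substrates can sit on it with no product made.

| flask | left-handed substrate | right-handed substrate | partner | protic impurity | free catalyst | remark | time |
|---|---|---|---|---|---|---|---|
| gamma | 0.10 M | 0.10 M | 0.050 M | 0.010 M | 20 mM | run made earlier |  |
| eta | 0.10 M | 0.10 M | 0.20 M | 0.010 M | 20 mM | run made earlier |  |
| flask | 0.10 M | 0.10 M | 0.100 M | 0.0100 M | 20 mM |  | 1.5 h |

| run | time / min | left-handed product / % | right-handed product / % | left-handed substrate / % |
|---|---|---|---|---|
| gamma | 8.00 | 2.4 | 2.0 | 47.4 |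
| gamma | 20.0 | 1.5 | 8.0 | 46.1 |
| gamma | 50.0 | 4.8 | 10.6 | 44.6 |
| gamma | 120 | 4.4 | 13.0 | 43.8 |
| eta | 25.0 | 13.1 | 31.1 | 35.7 |
| eta | 50.0 | 20.6 | 38.4 | 25.3 |
| eta | 80.0 | 24.6 | 43.5 | 21.4 |
| eta | 120 | 29.4 | 41.4 | 18.7 |

(scatter of a reading: 1 percentage point)

- free catalyst is single-handed; left-handed substrate and right-handed substrate are mirror images of each other, charged as a racemate, each of them at the stated concentration
- steps under discussion: free catalyst + left-handed substrate <-> catalyst intermediate A; free catalyst + right-handed substrate <-> catalyst intermediate B; partner + catalyst intermediate A -> free catalyst + left-handed product; partner + catalyst intermediate B -> free catalyst + right-handed product; 2 partner -> homo dimer; partner -> decomposed reagent; partner + protic impurity -> quenched reagent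
- an excess is the difference of the two amounts in percent of their sum
- an excess is below zero if the other one leads

* excess of left-handed product over right-handed product in the product at 10 min
* excess of left-handed product over right-handed product in the product at 1.5 h
* part of the left-handed substrate and right-handed substrate charged together that has reacted at 1.5 h

Climb from the fast end. By 25.0 min, the eta run had made 44.2 % product by reading, so one catalyst turn in that run took on average about 5.66 min. Loading is one part of a turn, and that average is short against 120 min, so expect the catalyst loaded within minutes. The slower rung is the using up of partner. The gamma-run product readings went from 15.4 % to 17.4 % between 50.0 min and 120 min, a rise of 2 percentage points on readings scattered by 1 point each. In the flask, with the impurity's charge subtracted, I reckon 0.0900 M of partner spared, less than the 0.200 M of substrates. So partner is the limiting reagent, and catalyst should end up still loaded.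

Now follow one spared partner molecule: it reaches a catalyst intermediate or is lost on its own. Product per spared partner by 120 min, any partner still unused counted as lost, reads 0.870 in the gamma run and 0.745 in the eta run. The flask's charge lies between theirs, so take the mean, 0.808, as the partner's chance. For the flask that gives 36.3 % product, and, counting substrate bound on the catalyst as reacted, 46.3 % reacted.

The forecast says −46 % and −39 % for the two excesses and 36 % reacted, “product is about 0.073 M, or about 36% conversion”, so its conversion stands below mine.

The flask gives −46.2 %, −40.1 % and 44.8 %.

    free catalyst + left-handed substrate ⇌ catalyst intermediate A (K = 18.0 M⁻¹, k = 440 M⁻¹ h⁻¹)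
    free catalyst + right-handed substrate ⇌ catalyst intermediate B (K = 170 M⁻¹, k = 2100 M⁻¹ h⁻¹)
    partner + catalyst intermediate A → free catalyst + left-handed product (k = 240 M⁻¹ h⁻¹)
    partner + catalyst intermediate B → free catalyst + right-handed product (k = 86.0 M⁻¹ h⁻¹)
    2 partner → homo dimer (k = 1.50 M⁻¹ h⁻¹)
    partner → decomposed reagent (k = 0.280 h⁻¹)
    partner + protic impurity → quenched reagent (k = 61.0 M⁻¹ h⁻¹)

In the flask, partner fell to 15.3 % of its charge at 0.750 h and 2.61 % at 1.50 h, and the step of partner with catalyst intermediate B had done half of its turnover up to 1.50 h by 0.265 h. At 1.50 h, product stood at 36.0 % against the reckoned 36.3 %, while catalyst intermediates A and B held 16.1 % and 71.8 % of the catalyst, 8.8 points of substrate beside the hold of 10.0 %. For the neighbour flask with 0.025 M of impurity, the same chance gives 40.3 % reacted, and that flask reached 40.2 %.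

The readings come from a simulation with constants of no real substance; scatter was added.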